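**Assumption:** in steps 7–8 the C9 epimer with C1 trans to C10 and the C1 anomer with OiVal cis to H9 (the natural valepotriate configuration) are the thermodynamic outcomes, and any minor epimers are separable.

## Retrosynthetic overview
1. Target ⇐ desilylation ⇐ one-pot double isovaleroylation of lactol **9**. This installs the C1 acylal and the C7 ester together.
2. Lactol **9** ⇐ hydrolysis and dienol lactolization of bis(methoxymethylene) compound **8**. The dihydropyran ring is formed last, via the 1,5-dialdehyde level.
3. **8** ⇐ double Wittig of 2-acylcyclopentenone **7** ⇐ carbonylative Stille of α-bromoenone **6** ⇐ α′-hydroxylation of **5** anti to the C7 silyl ether.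
4. The cyclopentenone is made first: enantioselective Brønsted-acid Piancatelli rearrangement of furylcarbinol **3** sets C7 and C8 trans. **3** comes from 2-lithio-3-bromofuran and a silyloxyacetaldehyde.

## Route

**Step 1**
Reactants: **1** 3-bromofuran; **2** 2-(tert-butyldiphenylsilyloxy)acetaldehyde
Product: **3** 1-(3-bromofuran-2-yl)-2-(TBDPSO)ethanol (racemic)
Conditions: LDA, THF, −78 °C, 1 h; add **2**, −78 → 0 °C; aq. NH4Cl
Reagents that add atoms: none
Why: Directed C2 lithiation of 3-bromofuran followed by 1,2-addition to the aldehyde; the racemic carbinol centre is destroyed as a planar furfuryl cation in step 2, so it does not matter.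

**Step 2**
Reactants: **3**; water
Product: **4** (4R,5R)-2-bromo-5-[(TBDPSO)methyl]-4-hydroxycyclopent-2-en-1-one (trans)
Conditions: chiral IDPi Brønsted acid (5 mol%, enantiomer chosen to give 4R,5R), MeCN/H2O 10:1, 60 °C, 24 h
Reagents that add atoms: water, O. Net isomerization: water supplies the new 4-OH and the carbinol OH is lost as water.
Why: Proposed new method: the acid ionizes the carbinol to an achiral furfuryl cation, water adds at furan C5, and ring opening gives a 2-hydroxypentadienyl cation ion-paired with the confined chiral anion. The anion's pocket sets the rotation sense of the conrotatory 4π-electrocyclization, so C7–O and C8–CH2OSi are formed trans and enantioselectively, and tautomerization gives the enone. The closest known reactions are the racemic Lewis-acid Piancatelli rearrangement, the chiral phosphoric acid-catalysed aza-Piancatelli, and Brønsted-acid asymmetric Nazarov cyclizations.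

**Step 3**
Reactants: **4**
Product: **5** (4R,5R)-2-bromo-5-[(TBDPSO)methyl]-4-(triethylsilyloxy)cyclopent-2-en-1-one
Conditions: TESOTf, 2,6-lutidine, CH2Cl2, −78 → 0 °C
Reagents that add atoms: TESOTf, CC[Si](CC)(CC)OS(=O)(=O)C(F)(F)F
Why: Silylation of the secondary OH prevents base consumption and β-elimination in step 4; the TES group is later removed under the mild acid of step 7.

**Step 4**
Reactants: **5**
Product: **6** (4S,5R)-2-bromo-5-hydroxy-5-[(TBDPSO)methyl]-4-(TESO)cyclopent-2-en-1-one
Conditions: LiHMDS, THF, −78 °C, 30 min; then 2-(phenylsulfonyl)-3-phenyloxaziridine, −78 °C, 1 h; aq. NH4Cl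
Reagents that add atoms: Davis oxaziridine (transfers O), O=S(=O)(c1ccccc1)N1OC1c1ccccc1
Why: C8–H is the only acidic α′ position, giving a kinetic enolate; Davis hydroxylation from the face anti to C7–OTES puts OH trans to C7–O and pushes C10 cis to C7–O, as in the target.

**Step 5**
Reactants: **6**; (acetoxymethyl)tributylstannane; CO
Product: **7** (4S,5R)-2-(2-acetoxyacetyl)-5-hydroxy-5-[(TBDPSO)methyl]-4-(TESO)cyclopent-2-en-1-one
Conditions: Pd2(dba)3 (3 mol%), AsPh3 (12 mol%), CuI (10 mol%), CO (1 atm), NMP, 50 °C
Reagents that add atoms: Bu3SnCH2OAc, CCCC[Sn](CCCC)(CCCC)COC(C)=O; carbon monoxide, [C-]#[O+]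
Why: Carbonylative Stille coupling at the α-bromoenone installs C4 (from CO) and C11 (CH2OAc) in one step; no stereocentre is touched.

**Step 6**
Reactants: **7**; methoxymethylenetriphenylphosphorane (from [Ph3PCH2OMe]Cl + KOtBu)
Product: **8** bis(methoxymethylene) compound
Conditions: [Ph3PCH2OMe]Cl (4 equiv), KOtBu (3.8 equiv), THF, 0 °C; add **7**, −78 °C → rt
Reagents that add atoms: COC=P(c1ccccc1)(c1ccccc1)c1ccccc1, which leaves =CHOMe at both C9 (C1 carbon) and C4 (C3 carbon)
Why: Wittig methoxymethylenation of both ketones adds C1 and C3 at aldehyde level; C9 becomes sp2 here and is re-set in step 7.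

**Step 7**
Reactants: **8**; water
Product: **9** lactol (C1 epimeric): C1(OH)–O2–C3=C4–C5=C6 dihydropyran fused to the cyclopentene, with C7-OH free
Conditions: CSA (10 mol%), THF/H2O 10:1, 0 → 23 °C, 3 h
Reagents that add atoms: water, O
Why: The two enol ethers hydrolyse and TES is lost, giving the 1,5-dialdehyde; the C3 aldehyde enolizes through its dienol and the enol oxygen closes onto the C1 aldehyde in the iridoid dialdehyde-to-enol-hemiacetal cyclization. Protonation at C9 sets the C9 stereocentre, with the thermodynamic C1/C10 trans isomer assumed.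

**Step 8**
Reactants: **9**; isovaleryl chloride
Product: **10** C1,C7-bis(isovalerate), C10-OTBDPS
Conditions: isovaleryl chloride (3 equiv), pyridine, DMAP (cat.), CH2Cl2, 0 °C
Reagents that add atoms: isovaleryl chloride, CC(C)CC(=O)Cl
Why: Acylation of the lactol OH and the secondary C7-OH occurs, while the tertiary C8-OH does not react; the anomeric effect favours the natural C1 configuration (see assumption).

**Step 9**
Reactants: **10**
Product: **11** target
Conditions: HF·pyridine, pyridine/THF, 0 → 23 °C
Reagents that add atoms: none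
Why: Buffered fluoride removes the primary TBDPS ether while the acylal, enol ether and esters survive.

## Compound list
| # | name | SMILES | role |
|---|---|---|---|
| 1 | 3-bromofuran | Brc1ccoc1 | starting material |
| 2 | 2-(TBDPSO)acetaldehyde | O=CCO[Si](c1ccccc1)(c1ccccc1)C(C)(C)C | starting material |
| 3 | 1-(3-bromofuran-2-yl)-2-(TBDPSO)ethanol, racemic | OC(CO[Si](c1ccccc1)(c1ccccc1)C(C)(C)C)c1occc1Br | intermediate |
| 4 | (4R,5R)-2-bromo-4-hydroxy-5-(TBDPSOCH2)cyclopent-2-en-1-one | O=C1C(Br)=C[C@H](O)[C@H]1CO[Si](c2ccccc2)(c2ccccc2)C(C)(C)C | intermediate |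
| 5 | 4-OTES ether of 4 | O=C1C(Br)=C[C@H](O[Si](CC)(CC)CC)[C@H]1CO[Si](c2ccccc2)(c2ccccc2)C(C)(C)C | intermediate |
| 6 | (4S,5R)-5-hydroxy analogue of 5 | O=C1C(Br)=C[C@H](O[Si](CC)(CC)CC)[C@]1(O)CO[Si](c2ccccc2)(c2ccccc2)C(C)(C)C | intermediate |
| 7 | 2-(acetoxyacetyl) enone | O=C1C(C(=O)COC(C)=O)=C[C@H](O[Si](CC)(CC)CC)[C@]1(O)CO[Si](c2ccccc2)(c2ccccc2)C(C)(C)C | intermediate |
| 8 | bis(methoxymethylene) compound | COC=C1C(C(=COC)COC(C)=O)=C[C@H](O[Si](CC)(CC)CC)[C@]1(O)CO[Si](c2ccccc2)(c2ccccc2)C(C)(C)C | intermediate |
| 9 | bicyclic lactol (C1 epimeric), C7-OH, C10-OTBDPS | CC(=O)OCC1=COC(O)[C@H]2C1=C[C@H](O)[C@]2(O)CO[Si](c3ccccc3)(c3ccccc3)C(C)(C)C | intermediate |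
| 10 | C1,C7-bis(isovalerate), C10-OTBDPS | CC(=O)OCC1=CO[C@@H](OC(=O)CC(C)C)[C@H]2C1=C[C@H](OC(=O)CC(C)C)[C@]2(O)CO[Si](c3ccccc3)(c3ccccc3)C(C)(C)C | intermediate |
| 11 | target | CC(=O)OCC1=CO[C@@H](OC(=O)CC(C)C)[C@H]2C1=C[C@H](OC(=O)CC(C)C)[C@]2(O)CO | target |

**Total steps:** 9. **Longest linear sequence:** 9 (from 1 and 2, all steps linear).

## Three steps most likely to fail
1. **Step 2 (proposed new asymmetric Piancatelli).** The 3-bromo and β-silyloxy groups disfavour furfuryl cation formation, and enantiocontrol is unproven. Fallback (known chemistry): racemic Piancatelli with Dy(OTf)3 in MeCN/H2O, then lipase (CAL-B, vinyl acetate) kinetic resolution of the trans-4-hydroxycyclopentenone.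
2. **Step 6 (double methoxymethylenation of a hindered, acidic-CH2 2-acylenone).** Fallback that changes the approach: Stille coupling of **6** with CH2=C(SnBu3)CH2OAc, C9 methoxymethylenation only, hydrolysis to the C1 lactol, then Wacker-type 6-endo oxypalladation/β-H elimination to form the C3=C4 enol ether.
3. **Step 7 (hydrolytic lactolization).** Acid may push the double bond to the C5=C9 isomer, cause retro-aldol at the β-hydroxy aldehyde, or epimerize C9. Fallback: build the pyran at the acid level instead. Hydrolyse only the C1 enol ether, do a Pinnick oxidation, form the enol lactone onto the C3 aldehyde (Ac2O/NaOAc), and reduce it with DIBAL at −78 °C to the C1 lactol.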